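**Retrosynthetic overview**

1. The target comes from flavanone 17 by removing two MOM ethers and one aryl acetate. Rings A and B are bought; ring C is the only ring made, and it is made last.
2. Ring C is closed at C4–C4a by intramolecular Friedel–Crafts acylation of the (S)-3-aryloxy-3-arylpropanoic acid 15. The feature that carries the strategy: in ring A the side-chain carbon C6 is para to C8a, the carbon bonded to O1. The O1 aryl ether of a 4-alkenyl-3,5-dioxygenated phenol therefore has two equivalent ortho carbons (future C4a and C8), and either closure gives the 6-substituted flavanone.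
3. The O1–C2 bond of 15 comes from Mitsunobu inversion of the (R)-β-hydroxy allyl ester 13 (asymmetric transfer hydrogenation of a β-keto ester) with the symmetric phenol 9.
4. The C6–C1″ bond of 9 comes from addition of the aryllithium of bis-MOM, mono-TIPS phloroglucinol to (S)-citronellal, followed by dehydration and desilylation.

Key step: step 11

Remark: flavanone numbering is used (O1, C2–C4, C4a, C5–C8, C8a; side chain C1″–C8″). C3″ is carried unchanged from (S)-citronellal, so material of high enantiomeric purity is assumed.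

**Route**

Step 1
Reactants: 1 phloroglucinol
Product: 2 3,5-bis(methoxymethoxy)phenol
Conditions: MOMCl (2.0 equiv), i-Pr2NEt (2.2 equiv), DMF, 0 °C to rt; chromatography to remove mono- and tris-ethers
Reagents that add atoms: chloromethyl methyl ether (MOMCl), COCCl
Why: Williamson-type O-alkylation of three equivalent phenols with an α-chloro ether; at two equivalents the bis-ether should be the main statistical product and is separable, and the mono-ether can be resubmitted.

Step 2
Reactants: 2 3,5-bis(methoxymethoxy)phenol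
Product: 3 [3,5-bis(methoxymethoxy)phenoxy]tri(propan-2-yl)silane
Conditions: TIPSCl (1.2 equiv), imidazole (2.5 equiv), DMF, rt
Reagents that add atoms: chlorotri(propan-2-yl)silane (TIPSCl), CC(C)[Si](Cl)(C(C)C)C(C)C
Why: Standard silylation of a phenol; the bulky, non-coordinating TIPS ether resists n-BuLi and does not direct metalation, so the next step goes between the two MOM ethers.

Step 3
Reactants: 3 [3,5-bis(methoxymethoxy)phenoxy]tri(propan-2-yl)silane; 4 (S)-citronellal
Product: 6 (3S)-1-[2,6-bis(methoxymethoxy)-4-{[tri(propan-2-yl)silyl]oxy}phenyl]-3,7-dimethyloct-6-en-1-ol (both C1 epimers), via aryllithium 5 (not isolated)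
Conditions: n-BuLi (1.1 equiv), THF, 0 °C, 1 h; then 4, −78 to −20 °C; then H2O
Reagents that add atoms: none
Why: Directed ortho-metalation at the carbon flanked by two MOM ethers, then 1,2-addition of the aryllithium to the aldehyde; the new carbinol centre is left uncontrolled because it is removed in step 4, and C3″ is not touched.

Step 4
Reactants: 6 (3S)-1-[2,6-bis(methoxymethoxy)-4-{[tri(propan-2-yl)silyl]oxy}phenyl]-3,7-dimethyloct-6-en-1-ol
Product: 8 {4-[(1E,3S)-3,7-dimethylocta-1,6-dien-1-yl]-3,5-bis(methoxymethoxy)phenoxy}tri(propan-2-yl)silane, via sulfamate ester 7 (not isolated)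
Conditions: methyl N-(triethylammoniosulfonyl)carbamate (Burgess reagent, 1.5 equiv), toluene, rt to 50 °C
Reagents that add atoms: none
Why: Burgess dehydration; the sulfamate of the electron-rich benzylic alcohol undergoes syn-elimination within the ion pair under neutral conditions, only C2″ carries β-hydrogens, and the E-styrene should result from the transition state with aryl and alkyl groups anti.

Step 5
Reactants: 8 {4-[(1E,3S)-3,7-dimethylocta-1,6-dien-1-yl]-3,5-bis(methoxymethoxy)phenoxy}tri(propan-2-yl)silane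
Product: 9 4-[(1E,3S)-3,7-dimethylocta-1,6-dien-1-yl]-3,5-bis(methoxymethoxy)phenol
Conditions: TBAF (1.1 equiv), AcOH (1.1 equiv), THF, 0 °C
Reagents that add atoms: none
Why: Fluoride cleavage of an aryl silyl ether; the acetic acid buffer keeps the medium near neutral so MOM ethers, alkenes and the allylic centre are unaffected.

Step 6
Reactants: 10 ethyl 3-(4-hydroxyphenyl)-3-oxopropanoate
Product: 11 prop-2-en-1-yl 3-(4-hydroxyphenyl)-3-oxopropanoate
Conditions: allyl alcohol (10 equiv), DMAP (0.2 equiv), 4 Å molecular sieves, toluene, 110 °C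
Reagents that add atoms: allyl alcohol, C=CCO
Why: Transesterification of a β-keto ester, driven by removal of ethanol; the allyl ester is chosen because it can later be removed under neutral conditions that spare an aryl acetate and do not trigger β-elimination of the aryloxide.

Step 7
Reactants: 11 prop-2-en-1-yl 3-(4-hydroxyphenyl)-3-oxopropanoate
Product: 12 prop-2-en-1-yl 3-[4-(acetyloxy)phenyl]-3-oxopropanoate
Conditions: Ac2O (1.1 equiv), pyridine (2 equiv), CH2Cl2, 0 °C to rt
Reagents that add atoms: acetic anhydride, CC(=O)OC(C)=O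
Why: Selective O-acetylation of the phenol; the acetate makes ring B electron-poor, which is needed for clean inversion in step 9 and for a stable C2–O bond in steps 11 and 12.

Step 8
Reactants: 12 prop-2-en-1-yl 3-[4-(acetyloxy)phenyl]-3-oxopropanoate
Product: 13 prop-2-en-1-yl (3R)-3-[4-(acetyloxy)phenyl]-3-hydroxypropanoate
Conditions: RuCl(p-cymene)[(R,R)-TsDPEN] (1 mol %), HCO2H/Et3N (5:2), CH2Cl2, 28 °C
Reagents that add atoms: none
Why: Asymmetric transfer hydrogenation of an aryl ketone; the (R,R)-ligand should give the (R)-carbinol through the six-membered CH/π-organised transition state, in the same sense as for acetophenone (to be confirmed by Mosher analysis before use), and the catalyst does not reduce the allyl group.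

Step 9
Reactants: 9 4-[(1E,3S)-3,7-dimethylocta-1,6-dien-1-yl]-3,5-bis(methoxymethoxy)phenol; 13 prop-2-en-1-yl (3R)-3-[4-(acetyloxy)phenyl]-3-hydroxypropanoate
Product: 14 prop-2-en-1-yl (3S)-3-[4-(acetyloxy)phenyl]-3-{4-[(1E,3S)-3,7-dimethylocta-1,6-dien-1-yl]-3,5-bis(methoxymethoxy)phenoxy}propanoate
Conditions: PPh3 (1.5 equiv), DIAD (1.5 equiv, slow addition), toluene, 0 °C to rt
Reagents that add atoms: none
Why: Mitsunobu etherification; the unhindered phenol displaces the alkoxyphosphonium group by SN2 with inversion, (R) to (S), which sets the future C2, and the acetoxy group and non-polar solvent disfavour ionisation.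

Step 10
Reactants: 14 prop-2-en-1-yl (3S)-3-[4-(acetyloxy)phenyl]-3-{4-[(1E,3S)-3,7-dimethylocta-1,6-dien-1-yl]-3,5-bis(methoxymethoxy)phenoxy}propanoate
Product: 15 (3S)-3-[4-(acetyloxy)phenyl]-3-{4-[(1E,3S)-3,7-dimethylocta-1,6-dien-1-yl]-3,5-bis(methoxymethoxy)phenoxy}propanoic acid
Conditions: Pd(PPh3)4 (5 mol %), N-methylaniline (3 equiv), THF, rt; pH 5 buffer work-up
Reagents that add atoms: none
Why: Tsuji–Trost deallylation; zerovalent palladium ionises the allyl ester to a π-allyl complex that the weakly nucleophilic aniline traps, so the acid is released without hydroxide and the aryl acetate, MOM ethers and β-aryloxy linkage remain.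

Step 11
Reactants: 15 (3S)-3-[4-(acetyloxy)phenyl]-3-{4-[(1E,3S)-3,7-dimethylocta-1,6-dien-1-yl]-3,5-bis(methoxymethoxy)phenoxy}propanoic acid
Product: 17 (2S)-2-[4-(acetyloxy)phenyl]-6-[(1E,3S)-3,7-dimethylocta-1,6-dien-1-yl]-5,7-bis(methoxymethoxy)-2,3-dihydro-4H-chromen-4-one, via mixed anhydride 16 (not isolated)
Conditions: (CF3CO)2O (1.2 equiv), 2,6-di-tert-butyl-4-methylpyridine (3 equiv), CH2Cl2, −40 to 0 °C; pH 7 buffer
Reagents that add atoms: none
Why: Trifluoroacetic anhydride converts the acid into mixed anhydride 16, whose acyl carbon is attacked by the ring carbon ortho to the ether oxygen (future C4a, activated by three oxygen donors), and proton loss to the buffer restores aromaticity; this is an intramolecular Friedel–Crafts acylation, and the closest known reaction is the anhydride- or polyphosphoric-acid-mediated cyclisation of 3-aryloxypropanoic acids to chroman-4-ones and flavanones. Ring C closes in a 6-exo-trig mode by forming C4–C4a. No stereocentre is created, and C2 and C3″ are spectators. Regioselectivity needs no control, because rotation about the O1–aryl bond interchanges the two ortho carbons, so both closures give the 6-alkenyl isomer. The step needs chemoselectivity for the arene over the two alkenes and over ionisation of the benzylic C2–O bond. This should come from the six-membered intramolecular delivery, from the high ring nucleophilicity that allows low temperature and near-stoichiometric anhydride, from the hindered pyridine that takes up trifluoroacetic acid, and from the acetoxy group on ring B that destabilises a cation at C2.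

Step 12
Reactants: 17 (2S)-2-[4-(acetyloxy)phenyl]-6-[(1E,3S)-3,7-dimethylocta-1,6-dien-1-yl]-5,7-bis(methoxymethoxy)-2,3-dihydro-4H-chromen-4-one
Product: 19 4-[(2S)-6-[(1E,3S)-3,7-dimethylocta-1,6-dien-1-yl]-5,7-dihydroxy-4-oxo-3,4-dihydro-2H-chromen-2-yl]phenyl acetate, via bis-silyl ether 18 (not isolated)
Conditions: TMSOTf (4 equiv), 2,2'-bipyridyl (6 equiv), CH3CN, 0 °C to rt; then H2O, rt
Reagents that add atoms: none
Why: Silyl triflate/bipyridyl cleavage of aromatic MOM ethers; each aryl oxygen is transferred to silicon while the methoxymethyl group is held as an N-alkylbipyridinium salt, and water then hydrolyses the aryl silyl ethers, so no free Brønsted acid meets the ortho-hydroxystyrene, the trisubstituted alkene or the C2–O bond, which the retained acetate still protects.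

Step 13
Reactants: 19 4-[(2S)-6-[(1E,3S)-3,7-dimethylocta-1,6-dien-1-yl]-5,7-dihydroxy-4-oxo-3,4-dihydro-2H-chromen-2-yl]phenyl acetate
Product: 20 (2S)-6-[(1E,3S)-3,7-dimethylocta-1,6-dien-1-yl]-5,7-dihydroxy-2-(4-hydroxyphenyl)-2,3-dihydro-4H-chromen-4-one (CNP0150993.1)
Conditions: K2CO3 (0.2 equiv), degassed MeOH, 0 °C, short reaction time; AcOH quench
Reagents that add atoms: none
Why: Base-catalysed methanolysis (transesterification) of an aryl acetate, which is fast at 0 °C; the 7-phenoxide formed first lowers the acidity of C3–H, which should suppress ring opening to the chalcone and so preserve C2.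

**Compound list**

1 | phloroglucinol | Oc1cc(O)cc(O)c1 | starting material
2 | 3,5-bis(methoxymethoxy)phenol | COCOc1cc(O)cc(OCOC)c1 | intermediate
3 | [3,5-bis(methoxymethoxy)phenoxy]tri(propan-2-yl)silane | COCOc1cc(OCOC)cc(O[Si](C(C)C)(C(C)C)C(C)C)c1 | intermediate
4 | (S)-citronellal | CC(C)=CCC[C@H](C)CC=O | starting material
5 | [2,6-bis(methoxymethoxy)-4-{[tri(propan-2-yl)silyl]oxy}phenyl]lithium | [Li]c1c(OCOC)cc(O[Si](C(C)C)(C(C)C)C(C)C)cc1OCOC | intermediate
6 | (3S)-1-[2,6-bis(methoxymethoxy)-4-{[tri(propan-2-yl)silyl]oxy}phenyl]-3,7-dimethyloct-6-en-1-ol (both C1 epimers) | CC(C)=CCC[C@H](C)CC(O)c1c(OCOC)cc(O[Si](C(C)C)(C(C)C)C(C)C)cc1OCOC | intermediate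
7 | triethylammonium salt of the N-(methoxycarbonyl)sulfamate ester of 6 | CC(C)=CCC[C@H](C)CC(OS(=O)(=O)[N-]C(=O)OC)c1c(OCOC)cc(O[Si](C(C)C)(C(C)C)C(C)C)cc1OCOC.CC[NH+](CC)CC | intermediate
8 | {4-[(1E,3S)-3,7-dimethylocta-1,6-dien-1-yl]-3,5-bis(methoxymethoxy)phenoxy}tri(propan-2-yl)silane | CC(C)=CCC[C@H](C)/C=C/c1c(OCOC)cc(O[Si](C(C)C)(C(C)C)C(C)C)cc1OCOC | intermediate
9 | 4-[(1E,3S)-3,7-dimethylocta-1,6-dien-1-yl]-3,5-bis(methoxymethoxy)phenol | CC(C)=CCC[C@H](C)/C=C/c1c(OCOC)cc(O)cc1OCOC | intermediate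
10 | ethyl 3-(4-hydroxyphenyl)-3-oxopropanoate | CCOC(=O)CC(=O)c1ccc(O)cc1 | starting material
11 | prop-2-en-1-yl 3-(4-hydroxyphenyl)-3-oxopropanoate | C=CCOC(=O)CC(=O)c1ccc(O)cc1 | intermediate
12 | prop-2-en-1-yl 3-[4-(acetyloxy)phenyl]-3-oxopropanoate | C=CCOC(=O)CC(=O)c1ccc(OC(C)=O)cc1 | intermediate
13 | prop-2-en-1-yl (3R)-3-[4-(acetyloxy)phenyl]-3-hydroxypropanoate | C=CCOC(=O)C[C@@H](O)c1ccc(OC(C)=O)cc1 | intermediate
14 | prop-2-en-1-yl (3S)-3-[4-(acetyloxy)phenyl]-3-{4-[(1E,3S)-3,7-dimethylocta-1,6-dien-1-yl]-3,5-bis(methoxymethoxy)phenoxy}propanoate | CC(C)=CCC[C@H](C)/C=C/c1c(OCOC)cc(O[C@@H](CC(=O)OCC=C)c2ccc(OC(C)=O)cc2)cc1OCOC | intermediate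
15 | (3S)-3-[4-(acetyloxy)phenyl]-3-{4-[(1E,3S)-3,7-dimethylocta-1,6-dien-1-yl]-3,5-bis(methoxymethoxy)phenoxy}propanoic acid | CC(C)=CCC[C@H](C)/C=C/c1c(OCOC)cc(O[C@@H](CC(=O)O)c2ccc(OC(C)=O)cc2)cc1OCOC | intermediate
16 | mixed anhydride of 15 with trifluoroacetic acid | CC(C)=CCC[C@H](C)/C=C/c1c(OCOC)cc(O[C@@H](CC(=O)OC(=O)C(F)(F)F)c2ccc(OC(C)=O)cc2)cc1OCOC | intermediate
17 | (2S)-2-[4-(acetyloxy)phenyl]-6-[(1E,3S)-3,7-dimethylocta-1,6-dien-1-yl]-5,7-bis(methoxymethoxy)-2,3-dihydro-4H-chromen-4-one | CC(C)=CCC[C@H](C)/C=C/c1c(OCOC)cc2c(c1OCOC)C(=O)C[C@@H](c1ccc(OC(C)=O)cc1)O2 | intermediate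
18 | (2S)-2-[4-(acetyloxy)phenyl]-6-[(1E,3S)-3,7-dimethylocta-1,6-dien-1-yl]-5,7-bis[(trimethylsilyl)oxy]-2,3-dihydro-4H-chromen-4-one | CC(C)=CCC[C@H](C)/C=C/c1c(O[Si](C)(C)C)cc2c(c1O[Si](C)(C)C)C(=O)C[C@@H](c1ccc(OC(C)=O)cc1)O2 | intermediate
19 | 4-[(2S)-6-[(1E,3S)-3,7-dimethylocta-1,6-dien-1-yl]-5,7-dihydroxy-4-oxo-3,4-dihydro-2H-chromen-2-yl]phenyl acetate | CC(C)=CCC[C@H](C)/C=C/c1c(O)cc2c(c1O)C(=O)C[C@@H](c1ccc(OC(C)=O)cc1)O2 | intermediate
20 | (2S)-6-[(1E,3S)-3,7-dimethylocta-1,6-dien-1-yl]-5,7-dihydroxy-2-(4-hydroxyphenyl)-2,3-dihydro-4H-chromen-4-one | CC(C)=CCC[C@H](C)/C=C/c1c(O)cc2c(c1O)C(=O)C[C@@H](c1ccc(O)cc1)O2 | target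

**Step count and risks**

Total steps: 13. Longest linear sequence: 10 steps (steps 1–5 and 9–13, from phloroglucinol); the keto ester branch (steps 6–8) joins at step 9.

Steps most likely to fail:

1. Step 11 (ring closure). The anhydride could acylate the electron-rich styrene, liberated acid could cleave the acetals, or the mixed anhydride could lose the aryloxide by ionisation or elimination at C2 with erosion of configuration. The fallback sets out from acid 15 and returns at flavanone 17. The carboxyl group would be converted under neutral conditions with 1-chloro-N,N,2-trimethylprop-1-en-1-amine in CH2Cl2 at 0 °C into (3S)-3-[4-(acetyloxy)phenyl]-3-{4-[(1E,3S)-3,7-dimethylocta-1,6-dien-1-yl]-3,5-bis(methoxymethoxy)phenoxy}propanoyl chloride F1. This pre-formed acyl chloride would then be cyclised in hexafluoropropan-2-ol at 0 °C with 2,6-di-tert-butyl-4-methylpyridine as acid scavenger. This is a hydrogen-bond-promoted Friedel–Crafts acylation with no anhydride and no Lewis acid present, so nothing in the flask can acylate the alkenes.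

2. Step 9 (Mitsunobu etherification). The activated β-hydroxy ester could undergo β-elimination to the cinnamate, or react partly by ionisation with incomplete inversion. The fallback sets out from hydroxy ester 13 and phenol 9 and returns at acid 15, so step 10 is then not needed; it removes the acidifying ester before the etherification.
   - Deallylation of 13 (Pd(PPh3)4, N-methylaniline) would give (3R)-3-[4-(acetyloxy)phenyl]-3-hydroxypropanoic acid F2.
   - BH3·SMe2 in THF at 0 °C, which reduces a carboxylic acid but not an aryl acetate, would give 4-[(1R)-1,3-dihydroxypropyl]phenyl acetate F3.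
   - Selective silylation of the primary hydroxyl (TBSCl, imidazole, CH2Cl2, −20 °C) would give 4-[(1R)-3-{[tert-butyl(dimethyl)silyl]oxy}-1-hydroxypropyl]phenyl acetate F4.
   - Mitsunobu reaction of F4 with 9 (PPh3, DIAD, toluene), for which no conjugated elimination product is available, would give 4-[(1S)-3-{[tert-butyl(dimethyl)silyl]oxy}-1-{4-[(1E,3S)-3,7-dimethylocta-1,6-dien-1-yl]-3,5-bis(methoxymethoxy)phenoxy}propyl]phenyl acetate F5.
   - HF·pyridine in THF/pyridine would give 4-[(1S)-1-{4-[(1E,3S)-3,7-dimethylocta-1,6-dien-1-yl]-3,5-bis(methoxymethoxy)phenoxy}-3-hydroxypropyl]phenyl acetate F6.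
   - Oxidation of F6 with TEMPO (cat.) and PhI(OAc)2 in CH3CN/H2O would give acid 15.

3. Step 4 (dehydration). The sulfamate could ionise fully to the strongly stabilised benzylic cation, which could then cyclise onto the C6″–C7″ alkene or give E/Z mixtures instead of undergoing clean syn-elimination. The fallback sets out from alcohol 6 and returns at styrene 8; it avoids any cation.
   - Dess–Martin oxidation of 6 would give (3S)-1-[2,6-bis(methoxymethoxy)-4-{[tri(propan-2-yl)silyl]oxy}phenyl]-3,7-dimethyloct-6-en-1-one F7.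
   - Enolisation with KN(SiMe3)2 and trapping with PhNTf2 in THF at −78 °C would give, through the Z-enolate expected for an aryl ketone, (1Z,3S)-1-[2,6-bis(methoxymethoxy)-4-{[tri(propan-2-yl)silyl]oxy}phenyl]-3,7-dimethylocta-1,6-dien-1-yl trifluoromethanesulfonate F8.
   - Reduction of F8 with Pd(OAc)2, PPh3, HCO2H and Bu3N in DMF at 60 °C replaces the triflate by hydrogen with retention of alkene geometry and would give the E-styrene 8.

**Further compounds**

F1 | step 11 | (3S)-3-[4-(acetyloxy)phenyl]-3-{4-[(1E,3S)-3,7-dimethylocta-1,6-dien-1-yl]-3,5-bis(methoxymethoxy)phenoxy}propanoyl chloride | CC(C)=CCC[C@H](C)/C=C/c1c(OCOC)cc(O[C@@H](CC(=O)Cl)c2ccc(OC(C)=O)cc2)cc1OCOC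
F2 | step 9 | (3R)-3-[4-(acetyloxy)phenyl]-3-hydroxypropanoic acid | OC(=O)C[C@@H](O)c1ccc(OC(C)=O)cc1
F3 | step 9 | 4-[(1R)-1,3-dihydroxypropyl]phenyl acetate | OCC[C@@H](O)c1ccc(OC(C)=O)cc1
F4 | step 9 | 4-[(1R)-3-{[tert-butyl(dimethyl)silyl]oxy}-1-hydroxypropyl]phenyl acetate | CC(C)(C)[Si](C)(C)OCC[C@@H](O)c1ccc(OC(C)=O)cc1
F5 | step 9 | 4-[(1S)-3-{[tert-butyl(dimethyl)silyl]oxy}-1-{4-[(1E,3S)-3,7-dimethylocta-1,6-dien-1-yl]-3,5-bis(methoxymethoxy)phenoxy}propyl]phenyl acetate | CC(C)=CCC[C@H](C)/C=C/c1c(OCOC)cc(O[C@@H](CCO[Si](C)(C)C(C)(C)C)c2ccc(OC(C)=O)cc2)cc1OCOC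
F6 | step 9 | 4-[(1S)-1-{4-[(1E,3S)-3,7-dimethylocta-1,6-dien-1-yl]-3,5-bis(methoxymethoxy)phenoxy}-3-hydroxypropyl]phenyl acetate | CC(C)=CCC[C@H](C)/C=C/c1c(OCOC)cc(O[C@@H](CCO)c2ccc(OC(C)=O)cc2)cc1OCOC
F7 | step 4 | (3S)-1-[2,6-bis(methoxymethoxy)-4-{[tri(propan-2-yl)silyl]oxy}phenyl]-3,7-dimethyloct-6-en-1-one | CC(C)=CCC[C@H](C)CC(=O)c1c(OCOC)cc(O[Si](C(C)C)(C(C)C)C(C)C)cc1OCOC
F8 | step 4 | (1Z,3S)-1-[2,6-bis(methoxymethoxy)-4-{[tri(propan-2-yl)silyl]oxy}phenyl]-3,7-dimethylocta-1,6-dien-1-yl trifluoromethanesulfonate | O=S(=O)(O/C(=C\[C@@H](C)CCC=C(C)C)c1c(OCOC)cc(O[Si](C(C)C)(C(C)C)C(C)C)cc1OCOC)C(F)(F)F
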